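**Plan**
- Retrosynthesis: the two primary alcohols (C9 and the ring B side chain) and the ring A phenol are traced back to an ethyl ester, a methyl ester and an aryl acetate; the C8–O4' ether bond and the C7–C8 bond are then cut together.
- Enabling feature: C8 carries the ether oxygen of ring B, the carbinol carbon C7 attached to ring A, and C9. This is an ester-bearing carbene carbon placed between a phenol O–H and an aldehyde C=O.
- Forward: sinapic acid 1 is hydrogenated to acid 2 and esterified to phenol 3. Phenol 3, ethyl diazoacetate 4 and vanillin acetate 5 are joined in one operation, through oxonium ylide 6, to the open-chain ester 7.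
- No ring is formed at any stage; ring A comes intact from 5 and ring B from 1. One LiAlH4 reduction of 7 gives the target 8.
- Stereochemistry: both centres (2S,3S in 7; C7 S and C8 R in 8) are set in the key step by a chiral zirconium–BINOL Lewis acid holding the aldehyde. The reduction leaves them alone; the C8 descriptor changes only because CO2Et becomes CH2OH.

Key step: step 3

Remark: the sense of induction of the zirconium–BINOL complex on this substrate pair cannot be predicted with confidence; the enantiomer of the ligand is chosen so that the (2S,3S)-adduct is formed, as checked in a first run.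

**Step 1**
Reactants: 1 sinapic acid, (E)-3-(4-hydroxy-3,5-dimethoxyphenyl)prop-2-enoic acid
Product: 2 3-(4-hydroxy-3,5-dimethoxyphenyl)propanoic acid (dihydrosinapic acid)
Conditions: H2 (1 atm), 10% Pd/C, MeOH, rt
Reagents that add atoms: none
Why: Heterogeneous catalytic hydrogenation saturates the cinnamic C=C bond, while the arene, the phenol, the methyl ethers and the acid are inert at one atmosphere and room temperature.

**Step 2**
Reactants: 2 3-(4-hydroxy-3,5-dimethoxyphenyl)propanoic acid
Product: 3 methyl 3-(4-hydroxy-3,5-dimethoxyphenyl)propanoate (methyl dihydrosinapate)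
Conditions: MeOH, H2SO4 (cat.), reflux
Reagents that add atoms: methanol, CO
Why: Fischer esterification in a large excess of methanol drives the acid to the methyl ester, and the hindered phenol is not alkylated under acid catalysis.

**Step 3**
Reactants: 3 methyl 3-(4-hydroxy-3,5-dimethoxyphenyl)propanoate; 4 ethyl diazoacetate; 5 vanillin acetate (4-formyl-2-methoxyphenyl acetate)
Product: 7 ethyl (2S,3S)-3-(4-acetoxy-3-methoxyphenyl)-3-hydroxy-2-[2,6-dimethoxy-4-(3-methoxy-3-oxopropyl)phenoxy]propanoate (anti, erythro), via oxonium ylide 6 (not isolated)
Conditions: Rh2(OAc)4 (2 mol%); catalyst pre-formed from Zr(OBu)4 (15 mol%) and 3,3'-diiodo-BINOL (30 mol%, enantiomer chosen for the 2S,3S configuration of 7) with the liberated butanol removed in vacuo; 4 Å MS, CH2Cl2, 0 °C to rt; 5 (2 equiv); 4 (1.5 equiv) added over 6 h by syringe pump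
Reagents that add atoms: none
Why: Proposed new method: Rh2(OAc)4 (divalent rhodium) expels N2 from 4 to give an electrophilic rhodium carbene, the phenol oxygen of 3 adds to it, and the resulting protic oxonium ylide 6 (in effect the enol of an aryloxyacetate) attacks through carbon the aldehyde 5 held on the chiral zirconium binolate before the 1,2-proton shift can end the sequence as plain O–H insertion, so the C8–O4' and C7–C8 bonds form in one operation and the phenolic proton ends on the C7 oxygen. The closest known reaction type is the Rh2(OAc)4/chiral zirconium–BINOL co-catalysed three-component coupling of aryl diazoacetates, alcohols and aldehydes by oxonium ylide trapping; an acceptor-only diazoacetate combined with a 2,6-disubstituted phenol has not been shown. No ring is closed; the step is a purely intermolecular chain assembly. C3 of 7 (C7, S) is set by the binolate of tetravalent zirconium, whose 3,3'-iodine atoms shield one face of the coordinated aldehyde, and C2 of 7 (C8, S) follows from the open, anti-selective transition state typical of zirconium–BINOL aldol catalysts, which gives the erythro adduct. The step needs chemoselectivity for O-attack on the carbene and for aldehyde trapping over proton shift: in 3 both ortho positions carry methoxy groups and the para position is alkylated, so oxygen is the only accessible nucleophilic site, and the acetate makes 5 more electrophilic than an alkoxybenzaldehyde. Slow addition of 4 into an excess of activated 5 keeps carbene dimerisation, carbonyl ylide formation and Lewis-acid-mediated homologation of the aldehyde down.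

**Step 4**
Reactants: 7 ethyl (2S,3S)-3-(4-acetoxy-3-methoxyphenyl)-3-hydroxy-2-[2,6-dimethoxy-4-(3-methoxy-3-oxopropyl)phenoxy]propanoate
Product: 8 4-[(1S,2R)-1,3-dihydroxy-2-[4-(3-hydroxypropyl)-2,6-dimethoxyphenoxy]propyl]-2-methoxyphenol (IN0404, erythro)
Conditions: LiAlH4 (excess), THF, 0 °C to rt; then H2O, sat. aq NH4Cl, 0 °C
Reagents that add atoms: none
Why: Hydride reduction with LiAlH4 converts both esters into primary alcohols and cleaves the aryl acetate to the phenol in the same operation, the usual end game of arylglycerol β-aryl ether syntheses, and neither stereocentre is touched because no bond at C7 or C8 is broken and the near-neutral cold work-up avoids quinone methide formation.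

**Compound list**
1 | sinapic acid, (E)-3-(4-hydroxy-3,5-dimethoxyphenyl)prop-2-enoic acid | COc1cc(/C=C/C(=O)O)cc(OC)c1O | starting material
2 | 3-(4-hydroxy-3,5-dimethoxyphenyl)propanoic acid | COc1cc(CCC(=O)O)cc(OC)c1O | intermediate
3 | methyl 3-(4-hydroxy-3,5-dimethoxyphenyl)propanoate | COC(=O)CCc1cc(OC)c(O)c(OC)c1 | intermediate
4 | ethyl diazoacetate | CCOC(=O)C=[N+]=[N-] | starting material
5 | vanillin acetate, 4-formyl-2-methoxyphenyl acetate | COc1cc(C=O)ccc1OC(C)=O | starting material
6 | protic oxonium ylide from the carbene of 4 and phenol 3 (drawn metal-free; not isolated) | CCOC(=O)[CH-][OH+]c1c(OC)cc(CCC(=O)OC)cc1OC | intermediate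
7 | ethyl (2S,3S)-3-(4-acetoxy-3-methoxyphenyl)-3-hydroxy-2-[2,6-dimethoxy-4-(3-methoxy-3-oxopropyl)phenoxy]propanoate | COc1cc([C@H](O)[C@@H](C(=O)OCC)Oc2c(OC)cc(CCC(=O)OC)cc2OC)ccc1OC(C)=O | intermediate
8 | 4-[(1S,2R)-1,3-dihydroxy-2-[4-(3-hydroxypropyl)-2,6-dimethoxyphenoxy]propyl]-2-methoxyphenol | COc1cc([C@H](O)[C@@H](CO)Oc2c(OC)cc(CCCO)cc2OC)ccc1O | target

**Step count**
Total steps: 4. Longest linear sequence: 4 steps (1 → 2 → 3 → 7 → 8).

**Steps most likely to fail**

1. Step 3 (the proposed new method). The ylide may undergo the 1,2-proton shift faster than it is trapped, so that only O–H insertion is seen, or the zirconium complex may give poor facial or anti/syn control. The fallback makes the same two bonds one after the other with known reactions, setting out from 3 and returning at 7. Phenol 3 is alkylated with ethyl bromoacetate (K2CO3, acetone, reflux) to ethyl 2-[2,6-dimethoxy-4-(3-methoxy-3-oxopropyl)phenoxy]acetate F1, which is also the insertion by-product of step 3 and can be collected from it. The aryloxy-substituted α-position, the more acidic of the two ester α-positions, is enolised with one equivalent of LiN(SiMe3)2 in THF at −78 °C and silylated with Me3SiCl to the ketene silyl acetal methyl 3-[4-[(2-ethoxy-2-trimethylsilyloxyethenyl)oxy]-3,5-dimethoxyphenyl]propanoate F2 (either double-bond geometry is acceptable). An anti-selective catalytic asymmetric Mukaiyama aldol addition of F2 to aldehyde 5 follows, with a catalyst prepared from Zr(OtBu)4 (tetravalent zirconium), (R)-3,3'-diiodo-BINOL, propanol and a trace of water in toluene at 0 °C. Mild acidic desilylation on work-up should then deliver ester 7.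

2. Step 4. The aluminium β-alkoxide may fragment by retro-aldol cleavage before the C9 ester is reduced, or C7 may epimerise through a quinone methide once the ring A phenoxide is unmasked and the mixture is worked up. The fallback sets out from 7 and returns at 8. The C7 hydroxyl is silylated (TBSOTf, 2,6-lutidine, CH2Cl2, −78 to 0 °C) to ethyl (2S,3S)-3-(4-acetoxy-3-methoxyphenyl)-3-[(tert-butyldimethylsilyl)oxy]-2-[2,6-dimethoxy-4-(3-methoxy-3-oxopropyl)phenoxy]propanoate F3, which can no longer undergo retro-aldol cleavage. Excess i-Bu2AlH in CH2Cl2 (−78 to 0 °C) reduces both esters and removes the acetate to give 4-[(1S,2R)-1-[(tert-butyldimethylsilyl)oxy]-3-hydroxy-2-[4-(3-hydroxypropyl)-2,6-dimethoxyphenoxy]propyl]-2-methoxyphenol F4. Bu4NF buffered with AcOH in THF at 0 °C then frees the carbinol to give 8. A silyl shift from O7 to O9 during the reduction would be harmless, since desilylation leads to 8 either way.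

3. Step 1. Hydrogen uptake may stop early through deactivation of the palladium surface by impurities of the plant-derived acid, or partial esterification in methanol may give a mixture. The fallback sets out from 1 and returns at 3, bypassing 2. Sinapic acid 1 is first esterified (MeOH, H2SO4 cat., reflux) to methyl (E)-3-(4-hydroxy-3,5-dimethoxyphenyl)prop-2-enoate F5. Its conjugated C=C bond is then reduced by hydride transfer with NaBH4 and NiCl2 (divalent nickel, as the hexahydrate) in MeOH at 0 °C, which gives 3 directly.

**Further compounds**
F1 | step 3 | ethyl 2-[2,6-dimethoxy-4-(3-methoxy-3-oxopropyl)phenoxy]acetate | CCOC(=O)COc1c(OC)cc(CCC(=O)OC)cc1OC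
F2 | step 3 | methyl 3-[4-[(2-ethoxy-2-trimethylsilyloxyethenyl)oxy]-3,5-dimethoxyphenyl]propanoate | CCOC(O[Si](C)(C)C)=COc1c(OC)cc(CCC(=O)OC)cc1OC
F3 | step 4 | ethyl (2S,3S)-3-(4-acetoxy-3-methoxyphenyl)-3-[(tert-butyldimethylsilyl)oxy]-2-[2,6-dimethoxy-4-(3-methoxy-3-oxopropyl)phenoxy]propanoate | COc1cc([C@H](O[Si](C)(C)C(C)(C)C)[C@@H](C(=O)OCC)Oc2c(OC)cc(CCC(=O)OC)cc2OC)ccc1OC(C)=O
F4 | step 4 | 4-[(1S,2R)-1-[(tert-butyldimethylsilyl)oxy]-3-hydroxy-2-[4-(3-hydroxypropyl)-2,6-dimethoxyphenoxy]propyl]-2-methoxyphenol | COc1cc([C@H](O[Si](C)(C)C(C)(C)C)[C@@H](CO)Oc2c(OC)cc(CCCO)cc2OC)ccc1O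
F5 | step 1 | methyl (E)-3-(4-hydroxy-3,5-dimethoxyphenyl)prop-2-enoate | COC(=O)/C=C/c1cc(OC)c(O)c(OC)c1
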